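**Strategy.** Everything rests on cutting the two C(quinone)–C(aryl) bonds: C2 and C5 of the central 1,4-benzoquinone ring each carry C1' of a 4-hydroxyphenyl ring, and the two sites are related by the twofold symmetry of that ring. One double Suzuki–Miyaura coupling therefore builds the whole terphenylquinone skeleton from 2,5-dibromo-3,6-dimethoxy-1,4-benzoquinone and a 4-oxygenated phenylboronic acid. The phenols are carried as p-methoxybenzyl ethers, not silyl ethers, because a silyl ether would not survive the alkaline unmasking of the quinone hydroxyls; they are removed last under neutral oxidative conditions. The side chains come from (E)-crotyl alcohol by Sharpless epoxidation and Z-selective olefination.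

Key step: step 2

Remark: both acyl groups are read from the SMILES as (2Z,4S,5S)-4,5-epoxyhex-2-enoyl, that is (2Z)-3-[(2S,3S)-3-methyloxiran-2-yl]prop-2-enoyl with a trans-epoxide.

**Route**

Step 1
Reactants: 1 tetrabromo-1,4-benzoquinone (bromanil)
Product: 2 2,5-dibromo-3,6-dimethoxy-1,4-benzoquinone
Conditions: NaOMe (2.05 equiv), MeOH, 0 °C → rt
Reagents that add atoms: sodium methoxide, C[O-].[Na+]
Why: Twofold addition–elimination (vinylogous acyl substitution) of methoxide on the tetrahaloquinone, in which the first methoxy group, as a vinylogous ester, deactivates its own double bond and the position conjugated to the same carbonyl, so the second methoxide should enter para to the first and the sparingly soluble product should crystallise before further substitution.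

Step 2
Reactants: 2 2,5-dibromo-3,6-dimethoxy-1,4-benzoquinone; 3 4-[(4-methoxybenzyl)oxy]phenylboronic acid (2.6 equiv)
Product: 4 2,5-bis{4-[(4-methoxybenzyl)oxy]phenyl}-3,6-dimethoxy-1,4-benzoquinone
Conditions: Pd(dppf)Cl2·CH2Cl2 (5 mol%), K3PO4, 1,4-dioxane, 80 °C, argon
Reagents that add atoms: none
Why: Pd(dppf)Cl2 is reduced in the flask to zerovalent palladium, which inserts into each C–Br bond of 2 (a vinylogous acyl bromide of an electron-poor quinone), and phosphate-assisted transmetalation from the arylboronic acid followed by reductive elimination forms the C2–C1' bond and then, in a second cycle, the C5–C1' bond. The closest known reaction type is the Suzuki–Miyaura coupling of halogenated alkoxybenzoquinones with arylboronic acids. No ring is closed and no stereocentre is created. The only selectivity needed is chemoselectivity: cross-coupling must outrun reduction of the quinone, displacement of bromide or methoxide by oxygen nucleophiles, and protodeboronation. This is secured by the O-methyl groups (neutral vinylogous esters instead of chelating, anionic hydroxyquinone oxygens), by a weak, poorly nucleophilic base in a non-hydroxylic solvent, and by base-stable benzyl-type ethers that cannot release a phenoxide. The two C–Br sites are equivalent by the symmetry of 2, so no regiochemical question arises and the monoarylated bromide should react on under the same conditions.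

Step 3
Reactants: 4 2,5-bis{4-[(4-methoxybenzyl)oxy]phenyl}-3,6-dimethoxy-1,4-benzoquinone
Product: 6 2,5-dihydroxy-3,6-bis{4-[(4-methoxybenzyl)oxy]phenyl}-1,4-benzoquinone, via disodium quinonediolate 5 (not isolated)
Conditions: 2 M aq. NaOH, MeOH/THF, rt → 50 °C; then 1 M HCl, 0 °C
Reagents that add atoms: sodium hydroxide, [Na+].[OH-]
Why: Saponification of the two vinylogous methyl esters by hydroxide addition–elimination at the methoxy-bearing ring carbons, to which the p-methoxybenzyl aryl ethers are inert, followed by protonation of the quinonediolate.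

Step 4
Reactants: 7 (E)-but-2-en-1-ol
Product: 8 (2S,3S)-2,3-epoxybutan-1-ol
Conditions: Ti(OiPr)4 (5 mol%), L-(+)-diisopropyl tartrate (6 mol%), t-BuOOH (isooctane), 4 Å molecular sieves, CH2Cl2, −20 °C; non-aqueous work-up, distillation
Reagents that add atoms: tert-butyl hydroperoxide, CC(C)(C)OO
Why: Sharpless asymmetric epoxidation, in which the catalyst formed from Ti(OiPr)4 and L-(+)-diisopropyl tartrate should deliver the peroxide oxygen to the face of the bound E-allylic alcohol that gives the (2S,3S)-epoxide, the trans relation of the two new stereocentres following from stereospecific syn addition to the E-alkene.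

Step 5
Reactants: 8 (2S,3S)-2,3-epoxybutan-1-ol
Product: 10 methyl (2Z)-3-[(2S,3S)-3-methyloxiran-2-yl]prop-2-enoate, via (2R,3S)-3-methyloxirane-2-carbaldehyde 9 (not isolated)
Conditions: Dess–Martin periodinane, CH2Cl2, 0 °C → rt; pentane, filtration through basic Al2O3; cold filtrate into (CF3CH2O)2P(O)CH2CO2Me, KN(SiMe3)2, 18-crown-6, THF, −78 °C
Reagents that add atoms: methyl bis(2,2,2-trifluoroethyl)phosphonoacetate, COC(=O)CP(=O)(OCC(F)(F)F)OCC(F)(F)F
Why: Dess–Martin oxidation should give the configurationally stable α,β-epoxy aldehyde, which is used in solution because it is volatile and water-soluble, and the Still–Gennari olefination (electron-poor phosphonate, dissociated potassium counter-ion) eliminates the kinetically formed adduct before it can equilibrate and so should give the Z-enoate without touching the epoxide stereocentres.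

Step 6
Reactants: 10 methyl (2Z)-3-[(2S,3S)-3-methyloxiran-2-yl]prop-2-enoate
Product: 11 potassium (2Z)-3-[(2S,3S)-3-methyloxiran-2-yl]prop-2-enoate
Conditions: KOSiMe3 (1.05 equiv), Et2O, 0 °C → rt; filtration under argon
Reagents that add atoms: potassium trimethylsilanolate, C[Si](C)(C)[O-].[K+]
Why: Anhydrous cleavage of the methyl ester with potassium trimethylsilanolate should precipitate the carboxylate salt, so the free Z-epoxy acid, which could lactonise by intramolecular epoxide opening, is never generated and neither the Z-alkene nor the epoxide meets aqueous acid or base.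

Step 7
Reactants: 6 2,5-dihydroxy-3,6-bis{4-[(4-methoxybenzyl)oxy]phenyl}-1,4-benzoquinone; 11 potassium (2Z)-3-[(2S,3S)-3-methyloxiran-2-yl]prop-2-enoate (2.6 equiv)
Product: 13 2,5-bis{4-[(4-methoxybenzyl)oxy]phenyl}-3,6-dioxocyclohexa-1,4-diene-1,4-diyl bis{(2Z)-3-[(2S,3S)-3-methyloxiran-2-yl]prop-2-enoate}, via mixed trichlorobenzoic anhydride 12 (not isolated)
Conditions: 11, 2,4,6-Cl3C6H2COCl (2.6 equiv), THF, 0 °C → rt; then 6, Et3N (2.0 equiv), DMAP (0.1 equiv), THF, 0 °C → rt
Reagents that add atoms: none
Why: Yamaguchi-type mixed-anhydride acylation, in which the bis(triethylammonium) quinonediolate (a vinylogous carboxylate) attacks the unhindered enoyl carbonyl of 12 while the 2,6-dichloro-flanked aroyl carbonyl is shielded, acyl transfer under DMAP catalysis being reversible enough to end in the conjugated 1,4-quinone diester, and the low temperature, the absence of free amine and the small DMAP charge guarding the Z-alkenes and the epoxides.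

Step 8
Reactants: 13 2,5-bis{4-[(4-methoxybenzyl)oxy]phenyl}-3,6-dioxocyclohexa-1,4-diene-1,4-diyl bis{(2Z)-3-[(2S,3S)-3-methyloxiran-2-yl]prop-2-enoate}
Product: 14 2,5-bis(4-hydroxyphenyl)-3,6-dioxocyclohexa-1,4-diene-1,4-diyl bis{(2Z)-3-[(2S,3S)-3-methyloxiran-2-yl]prop-2-enoate} (CNP0407724.1)
Conditions: DDQ (3 equiv), CH2Cl2/pH 7 phosphate buffer (18:1), 0 °C → rt; work-up without base
Reagents that add atoms: none
Why: Oxidative cleavage of the p-methoxybenzyl aryl ethers with DDQ (hydride abstraction from the benzylic CH2 of the electron-rich anisyl ring, then hydrolysis of the oxocarbenium ion to phenol and anisaldehyde) runs at neutral pH without base, fluoride or strong acid, so the acyloxyquinone esters, the Z-enoates and the epoxides, which offer DDQ no oxidisable site, should survive.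

**Compound list**

1 | tetrabromo-1,4-benzoquinone (bromanil) | O=C1C(Br)=C(Br)C(=O)C(Br)=C1Br | starting material
2 | 2,5-dibromo-3,6-dimethoxy-1,4-benzoquinone | COC1=C(Br)C(=O)C(OC)=C(Br)C1=O | intermediate
3 | 4-[(4-methoxybenzyl)oxy]phenylboronic acid | COc1ccc(COc2ccc(B(O)O)cc2)cc1 | starting material
4 | 2,5-bis{4-[(4-methoxybenzyl)oxy]phenyl}-3,6-dimethoxy-1,4-benzoquinone | COC1=C(c2ccc(OCc3ccc(OC)cc3)cc2)C(=O)C(OC)=C(c2ccc(OCc3ccc(OC)cc3)cc2)C1=O | intermediate
5 | disodium 2,5-bis{4-[(4-methoxybenzyl)oxy]phenyl}-3,6-dioxocyclohexa-1,4-diene-1,4-diolate | [Na+].[Na+].[O-]C1=C(c2ccc(OCc3ccc(OC)cc3)cc2)C(=O)C([O-])=C(c2ccc(OCc3ccc(OC)cc3)cc2)C1=O | intermediate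
6 | 2,5-dihydroxy-3,6-bis{4-[(4-methoxybenzyl)oxy]phenyl}-1,4-benzoquinone | OC1=C(c2ccc(OCc3ccc(OC)cc3)cc2)C(=O)C(O)=C(c2ccc(OCc3ccc(OC)cc3)cc2)C1=O | intermediate
7 | (E)-but-2-en-1-ol | C/C=C/CO | starting material
8 | (2S,3S)-2,3-epoxybutan-1-ol, trans-epoxide | C[C@@H]1O[C@H]1CO | intermediate
9 | (2R,3S)-3-methyloxirane-2-carbaldehyde | C[C@@H]1O[C@H]1C=O | intermediate
10 | methyl (2Z)-3-[(2S,3S)-3-methyloxiran-2-yl]prop-2-enoate | C[C@@H]1O[C@H]1/C=C\C(=O)OC | intermediate
11 | potassium (2Z)-3-[(2S,3S)-3-methyloxiran-2-yl]prop-2-enoate | C[C@@H]1O[C@H]1/C=C\C(=O)[O-].[K+] | intermediate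
12 | (2Z)-3-[(2S,3S)-3-methyloxiran-2-yl]prop-2-enoic 2,4,6-trichlorobenzoic anhydride | C[C@@H]1O[C@H]1/C=C\C(=O)OC(=O)c1c(Cl)cc(Cl)cc1Cl | intermediate
13 | 2,5-bis{4-[(4-methoxybenzyl)oxy]phenyl}-3,6-dioxocyclohexa-1,4-diene-1,4-diyl bis{(2Z)-3-[(2S,3S)-3-methyloxiran-2-yl]prop-2-enoate} | C[C@@H]1O[C@H]1/C=C\C(=O)OC1=C(c2ccc(OCc3ccc(OC)cc3)cc2)C(=O)C(OC(=O)/C=C\[C@@H]2O[C@H]2C)=C(c2ccc(OCc3ccc(OC)cc3)cc2)C1=O | intermediate
14 | 2,5-bis(4-hydroxyphenyl)-3,6-dioxocyclohexa-1,4-diene-1,4-diyl bis{(2Z)-3-[(2S,3S)-3-methyloxiran-2-yl]prop-2-enoate} | C[C@@H]1O[C@H]1/C=C\C(=O)OC1=C(c2ccc(O)cc2)C(=O)C(OC(=O)/C=C\[C@@H]2O[C@H]2C)=C(c2ccc(O)cc2)C1=O | target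

**Step count and risks**

Total step count: 8. Longest linear sequence: 5 steps (steps 1, 2, 3, 7, 8; the side-chain branch, steps 4, 5, 6, 7, 8, is equally long).

The three steps most likely to fail:

Step 7 (acylation). The Z-enoyl unit may isomerise to E by reversible conjugate addition of DMAP or chloride to the activated acyl species, the carboxylate may open its own epoxide before it is activated, and the reaction may stall after the first acylation. The fallback sets out from 11 and 6 and comes back at 13. Salt 11 would be treated with oxalyl chloride in CH2Cl2 at 0 °C, with no proton source present, to give (2Z)-3-[(2S,3S)-3-methyloxiran-2-yl]prop-2-enoyl chloride F1. Diol 6 would be converted with Ag2O in acetonitrile into the disilver quinonediolate F2. The two would then be combined in CH2Cl2 at 0 °C, where precipitation of AgCl should drive the O-acylation to 13 without amine base or nucleophilic catalyst.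

Step 8 (final deprotection). Oxidation of the aryl p-methoxybenzyl ethers may be slow, so that long contact with wet DDQ causes hydrolytic loss of the acyl groups or leaves the deprotection incomplete. The fallback sets out from 6 and comes back at 14; it moves the ether cleavage ahead of the acylation and ends with a fluoride-labile group. CF3CO2H/anisole in CH2Cl2 would convert 6 into 2,5-dihydroxy-3,6-bis(4-hydroxyphenyl)-1,4-benzoquinone (atromentin) F3. Silylation of all four hydroxyls with t-BuMe2SiCl/imidazole in DMF would give the tetrakis(silyl) compound F4, whose two vinylogous silyl esters should hydrolyse selectively in AcOH/THF/H2O to 2,5-bis[4-(tert-butyldimethylsilyloxy)phenyl]-3,6-dihydroxy-1,4-benzoquinone F5. Acylation with 12 as in step 7 would give the bis(silyl) diester F6. The aryl silyl ethers would then be cleaved with Bu4NF buffered with acetic acid in THF at 0 °C, so that no phenoxide is set free, to give 14.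

Step 2 (key coupling). The quinone may be reduced to its hydroquinone by the palladium/boronic acid system, bromide or methoxide may be displaced by oxygen nucleophiles, or the reaction may stop after one arylation. The fallback sets out from 2 and comes back at 4; it moves the coupling to the arene oxidation level. Reduction of 2 with Na2S2O4 would give 2,5-dibromo-3,6-dimethoxybenzene-1,4-diol F7, and methylation (MeI, K2CO3, acetone) would give 1,4-dibromo-2,3,5,6-tetramethoxybenzene F8. Twofold Suzuki–Miyaura coupling with 3 under ordinary aqueous conditions (Pd(PPh3)4, K2CO3, toluene/EtOH/H2O, 90 °C) would give 1,4-bis{4-[(4-methoxybenzyl)oxy]phenyl}-2,3,5,6-tetramethoxybenzene F9. Oxidative demethylation with (NH4)2Ce(NO3)6 (2.2 equiv, MeCN/H2O, 0 °C, short contact) should then give quinone 4, since the fully oxygenated central ring is oxidised far more readily than the anisyl ethers.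

Further compounds
F1 | step 7 | (2Z)-3-[(2S,3S)-3-methyloxiran-2-yl]prop-2-enoyl chloride | C[C@@H]1O[C@H]1/C=C\C(Cl)=O
F2 | step 7 | disilver 2,5-bis{4-[(4-methoxybenzyl)oxy]phenyl}-3,6-dioxocyclohexa-1,4-diene-1,4-diolate | [Ag+].[Ag+].[O-]C1=C(c2ccc(OCc3ccc(OC)cc3)cc2)C(=O)C([O-])=C(c2ccc(OCc3ccc(OC)cc3)cc2)C1=O
F3 | step 8 | 2,5-dihydroxy-3,6-bis(4-hydroxyphenyl)-1,4-benzoquinone (atromentin) | OC1=C(c2ccc(O)cc2)C(=O)C(O)=C(c2ccc(O)cc2)C1=O
F4 | step 8 | 2,5-bis(tert-butyldimethylsilyloxy)-3,6-bis[4-(tert-butyldimethylsilyloxy)phenyl]-1,4-benzoquinone | CC(C)(C)[Si](C)(C)OC1=C(c2ccc(O[Si](C)(C)C(C)(C)C)cc2)C(=O)C(O[Si](C)(C)C(C)(C)C)=C(c2ccc(O[Si](C)(C)C(C)(C)C)cc2)C1=O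
F5 | step 8 | 2,5-bis[4-(tert-butyldimethylsilyloxy)phenyl]-3,6-dihydroxy-1,4-benzoquinone | OC1=C(c2ccc(O[Si](C)(C)C(C)(C)C)cc2)C(=O)C(O)=C(c2ccc(O[Si](C)(C)C(C)(C)C)cc2)C1=O
F6 | step 8 | 2,5-bis[4-(tert-butyldimethylsilyloxy)phenyl]-3,6-dioxocyclohexa-1,4-diene-1,4-diyl bis{(2Z)-3-[(2S,3S)-3-methyloxiran-2-yl]prop-2-enoate} | C[C@@H]1O[C@H]1/C=C\C(=O)OC1=C(c2ccc(O[Si](C)(C)C(C)(C)C)cc2)C(=O)C(OC(=O)/C=C\[C@@H]2O[C@H]2C)=C(c2ccc(O[Si](C)(C)C(C)(C)C)cc2)C1=O
F7 | step 2 | 2,5-dibromo-3,6-dimethoxybenzene-1,4-diol | COc1c(Br)c(O)c(OC)c(Br)c1O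
F8 | step 2 | 1,4-dibromo-2,3,5,6-tetramethoxybenzene | COc1c(Br)c(OC)c(OC)c(Br)c1OC
F9 | step 2 | 1,4-bis{4-[(4-methoxybenzyl)oxy]phenyl}-2,3,5,6-tetramethoxybenzene | COc1c(-c2ccc(OCc3ccc(OC)cc3)cc2)c(OC)c(OC)c(-c2ccc(OCc3ccc(OC)cc3)cc2)c1OC
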